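## Retrosynthetic overview

1. Guaiane numbering is used for the terpene part (ring A = C1–C5, ring B = C1, C5–C10, C9' = benzylic carbon). The strategy rests on the homoallylic alcohol of ring B, C5=C6–C7–C11(OH), read as an opened gem-dimethylcyclopropane C6–C7–C11 next to a C5 cation.
2. Target ⇐ tri-O-methyl dialdehyde 29 (thiolate demethylation) ⇐ 24 (two aryllithium formylations) ⇐ 10(14)-ene 23 (hydroxyl-directed hydrogenation sets C10).
3. 23 ⇐ enyne 22: gold-triggered closure of ring B (C1–C10), relayed through the cyclopropane (C6–C11 cleavage, water capture at C11).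
4. 22 ⇐ ring A enol triflate 13 + cis-cyclopropylzinc 20 (Negishi coupling); 20 comes from copper-catalysed carbomagnesiation of 3,3-dimethylcyclopropene.
5. 13 ⇐ dihydrocoumarin 5: organocatalytic Friedel–Crafts sets C9', lactone-tethered enolate alkylation sets C4, SmI2 acyl substitution closes ring A. Ring order: A, cyclopropane, B.

Key step: step 13

Assumption: the cis-cyclopropylmetal is made by carbometalation of a cyclopropene rather than by degrading a chiral-pool cyclopropanecarboxylic acid, because a cyclopropyl radical would lose the cis geometry that the ring closure needs; the sense of both catalytic asymmetric steps is taken from the usual models, and both catalyst antipodes are available.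

## Route

Step 1
Reactants: 1 isovaleraldehyde (3-methylbutanal)
Product: 2 (E)-5-methylhex-2-enal
Conditions: Ph3P=CHCHO (0.8 equiv), toluene, 80 °C
Reagents that add atoms: (triphenylphosphoranylidene)acetaldehyde, O=CC=P(c1ccccc1)(c1ccccc1)c1ccccc1
Why: Wittig olefination with a stabilised ylide gives the E-enal, and the aldehyde in excess limits a second homologation.

Step 2
Reactants: 2 (E)-5-methylhex-2-enal; 3 3,5-dimethoxyphenol
Product: 4 (4R)-5,7-dimethoxy-4-(2-methylpropyl)chroman-2-ol (both anomers)
Conditions: (S)-α,α-diphenylprolinol trimethylsilyl ether (20 mol %), PhCO2H (20 mol %), CH2Cl2, 0 °C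
Reagents that add atoms: none
Why: Iminium-ion organocatalysis (Friedel–Crafts alkylation ortho to the phenol OH, then hemiacetal closure): the arene should add to the E-iminium on the face away from the CPh2(OSiMe3) group, setting C9' (chroman C4) as R, while the unselective lactol carbon is oxidised in step 3.

Step 3
Reactants: 4 (4R)-5,7-dimethoxy-4-(2-methylpropyl)chroman-2-ol
Product: 5 (4R)-5,7-dimethoxy-4-(2-methylpropyl)-3,4-dihydro-2H-chromen-2-one
Conditions: (Pr4N)RuO4 (5 mol %), N-methylmorpholine N-oxide (1.5 equiv), 4 Å MS, CH2Cl2, rt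
Reagents that add atoms: none
Why: Ley–Griffith oxidation of the lactol to the lactone, which does not touch the benzylic stereocentre.

Step 4
Reactants: 5 (4R)-5,7-dimethoxy-4-(2-methylpropyl)-3,4-dihydro-2H-chromen-2-one
Product: 7 (3R,4R)-5,7-dimethoxy-3-methyl-4-(2-methylpropyl)-3,4-dihydro-2H-chromen-2-one, via lithium enolate 6 (not isolated)
Conditions: LiN(SiMe3)2 (1.05 equiv), THF, −78 °C; MeI, −78 → −40 °C
Reagents that add atoms: iodomethane, CI
Why: Enolate alkylation; methyl should enter trans to the isobutyl group, but this centre is made planar again in step 5, so its configuration does not matter.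

Step 5
Reactants: 7 (3R,4R)-5,7-dimethoxy-3-methyl-4-(2-methylpropyl)-3,4-dihydro-2H-chromen-2-one
Product: 9 (3R,4S)-3-(3-iodopropyl)-5,7-dimethoxy-3-methyl-4-(2-methylpropyl)-3,4-dihydro-2H-chromen-2-one, via lithium enolate 8 (not isolated)
Conditions: LiN(i-Pr)2 (1.1 equiv), THF, −78 °C; DMPU, I(CH2)3I (4 equiv), −78 → −30 °C
Reagents that add atoms: 1,3-diiodopropane, ICCCI
Why: Enolate alkylation builds the quaternary C4 (guaiane numbering): the neighbouring isobutyl group, held pseudoaxial by the peri methoxy group, blocks one face of the ring enolate, so the iodide should enter trans to it and leave methyl cis to isobutyl, as the target requires.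

Step 6
Reactants: 9 (3R,4S)-3-(3-iodopropyl)-5,7-dimethoxy-3-methyl-4-(2-methylpropyl)-3,4-dihydro-2H-chromen-2-one
Product: 10 (2R)-2-[(1S)-1-(2-hydroxy-4,6-dimethoxyphenyl)-3-methylbutyl]-2-methylcyclopentan-1-one (in equilibrium with its cyclic hemiketal)
Conditions: SmI2 (2.5 equiv), tris(dibenzoylmethanato)iron (2 mol %), THF, −30 °C → rt; aq. NH4Cl
Reagents that add atoms: none
Why: Samarium Barbier-type intramolecular nucleophilic acyl substitution: the alkylsamarium from the primary iodide attacks the aryl ester carbonyl 5-exo and the hemiketal alkoxide stops a second addition, which closes ring A without touching a stereocentre.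

Step 7
Reactants: 10 (2R)-2-[(1S)-1-(2-hydroxy-4,6-dimethoxyphenyl)-3-methylbutyl]-2-methylcyclopentan-1-one
Product: 11 (2R)-2-methyl-2-[(1S)-3-methyl-1-(2,4,6-trimethoxyphenyl)butyl]cyclopentan-1-one
Conditions: MeI (3 equiv), K2CO3, DMF, 40 °C
Reagents that add atoms: iodomethane, CI
Why: Williamson methylation of the phenol, which also pulls the hemiketal equilibrium over to the open ketone.

Step 8
Reactants: 11 (2R)-2-methyl-2-[(1S)-3-methyl-1-(2,4,6-trimethoxyphenyl)butyl]cyclopentan-1-one
Product: 13 (5R)-5-methyl-5-[(1R)-3-methyl-1-(2,4,6-trimethoxyphenyl)butyl]cyclopent-1-en-1-yl trifluoromethanesulfonate, via potassium enolate 12 (not isolated)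
Conditions: KN(SiMe3)2, THF, −78 °C; PhNTf2, −78 → 0 °C; H2O
Reagents that add atoms: N-phenylbis(trifluoromethanesulfonimide), O=S(=O)(N(c1ccccc1)S(=O)(=O)C(F)(F)F)C(F)(F)F
Why: Enol triflate formation; only C1 carries α-hydrogens, so a single enolate and a single triflate can form.

Step 9
Reactants: 14 3-methylbut-2-enal
Product: 15 3-methylbut-2-enal p-toluenesulfonylhydrazone
Conditions: TsNHNH2 (1.0 equiv), MeOH, rt
Reagents that add atoms: p-toluenesulfonohydrazide, Cc1ccc(cc1)S(=O)(=O)NN
Why: Condensation of the aldehyde with the sulfonylhydrazide gives the crystalline hydrazone.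

Step 10
Reactants: 15 3-methylbut-2-enal p-toluenesulfonylhydrazone
Product: 16 3,3-dimethylcyclopropene
Conditions: NaOMe (1.1 equiv), diglyme, 150–160 °C, N2 stream into a −78 °C trap
Reagents that add atoms: none
Why: Bamford–Stevens reaction: the hydrazone salt loses sulfinate and dinitrogen, and the vinylcarbene closes to the cyclopropene, which is swept out of the hot mixture as it forms.

Step 11
Reactants: 16 3,3-dimethylcyclopropene; 17 (4-bromobut-1-yn-1-yl)trimethylsilane; 13 ring A enol triflate
Product: 21 2-[(1R)-1-{(1R)-2-[(1S,3R)-2,2-dimethyl-3-(4-trimethylsilylbut-3-yn-1-yl)cyclopropyl]-1-methylcyclopent-2-en-1-yl}-3-methylbutyl]-1,3,5-trimethoxybenzene, via butynylmagnesium bromide 18 (not isolated), via cyclopropylmagnesium bromide 19 (not isolated), via cyclopropylzinc bromide 20 (not isolated)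
Conditions: 17, Mg, THF, rt; 16 (1.5 equiv), CuBr·SMe2 (5 mol %), Josiphos SL-J001 (6 mol %), Et2O, −30 °C; ZnBr2, THF, 0 °C; 13 (0.6 equiv), Pd(OAc)2 (5 mol %), SPhos (10 mol %), 50 °C
Reagents that add atoms: none
Why: Copper-catalysed enantioselective syn-carbomagnesiation of the cyclopropene sets C7 and the cis relation at C6 under ligand control (the ligand antipode is chosen for the 7R series), and the configurationally stable cyclopropylmetal is transmetalated to zinc and joined to the triflate by Negishi coupling with retention.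

Step 12
Reactants: 21 silylated enyne
Product: 22 2-[(1R)-1-{(1R)-2-[(1S,3R)-3-(but-3-yn-1-yl)-2,2-dimethylcyclopropyl]-1-methylcyclopent-2-en-1-yl}-3-methylbutyl]-1,3,5-trimethoxybenzene
Conditions: K2CO3, MeOH, rt
Reagents that add atoms: none
Why: Methoxide-mediated protodesilylation of the alkynylsilane frees the terminal alkyne and leaves the vinylcyclopropane untouched.

Step 13
Reactants: 22 enyne (ring A cyclopentene with the cis-cyclopropane and butynyl chain)
Product: 23 (1R,4R,7R)-4-[(1R)-3-methyl-1-(2,4,6-trimethoxyphenyl)butyl]guaia-5,10(14)-dien-11-ol (guaiane numbering)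
Conditions: Ph3PAuNTf2 (5 mol %), H2O (5 equiv), 1,4-dioxane, 23 °C
Reagents that add atoms: water, O
Why: Proposed new method: cationic monovalent gold binds the terminal alkyne and the cyclopentene attacks its internal carbon C10 through the distal alkene carbon C1, which closes ring B and puts the charge on C5, a tertiary cyclopropylcarbinyl centre; the C6–C11 bond then opens to give C5=C6 and a tertiary C11 cation that water captures, and protodeauration leaves the C10 methylene. The closest known reactions are gold-catalysed hydroxycyclisations of 1,6-enynes and the Julia-type opening of cyclopropylcarbinyl cations, but a 1,7-enyne closure relayed through a cyclopropane has not been shown. Ring B (seven-membered) closes exo-dig at the alkyne and endo with respect to the C1=C5 alkene. The only new stereocentre, C1, should be set by attack on the cyclopentene face cis to the C4 methyl and anti to the C9' arm, while C7 is carried over from 22 because none of its bonds is touched. The step needs attack through C1 and not C5, cleavage of C6–C11 and not C6–C7, and water capture in place of proton loss: the first is secured by the cyclopropyl-stabilised tertiary cation at C5, the second by the gem-dimethyl group that makes C11 tertiary, and the third by excess water in a non-nucleophilic solvent.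

Step 14
Reactants: 23 guaia-5,10(14)-dien-11-ol derivative
Product: 24 (1R,4R,7R,10R)-4-[(1R)-3-methyl-1-(2,4,6-trimethoxyphenyl)butyl]guai-5-en-11-ol
Conditions: [Ir(cod)(PCy3)(py)]PF6 (5 mol %), H2 (1 atm), CH2Cl2, 0 °C
Reagents that add atoms: none
Why: Hydroxyl-directed hydrogenation (Crabtree catalyst): the C11 hydroxyl binds iridium and hydrogen should reach the C10 methylene from the face of the C7 side chain, which is also the C1–H face, giving 10R, while the hindered trisubstituted C5=C6 alkene reacts more slowly.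

Step 15
Reactants: 24 guai-5-en-11-ol derivative
Product: 26 (1R,4R,7R,10R)-4-[(1R)-1-(3-formyl-2,4,6-trimethoxyphenyl)-3-methylbutyl]guai-5-en-11-ol, via aryllithium 25 (not isolated)
Conditions: n-BuLi (2.5 equiv), TMEDA, THF, 0 °C; DMF, 0 °C → rt; H2O
Reagents that add atoms: N,N-dimethylformamide, CN(C)C=O
Why: Directed ortho-lithiation at an arene position flanked by two methoxy groups (after deprotonation of the alcohol) and formylation with DMF; base-only conditions spare the alkene and the tertiary alcohol.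

Step 16
Reactants: 26 mono-aldehyde
Product: 29 (1R,4R,7R,10R)-4-[(1R)-1-(3,5-diformyl-2,4,6-trimethoxyphenyl)-3-methylbutyl]guai-5-en-11-ol, via alpha-amino alkoxide 27 (not isolated), via aryllithium 28 (not isolated)
Conditions: LiNMe2 (2.2 equiv), THF, −40 °C; s-BuLi (2.5 equiv), −40 → −10 °C; DMF; H2O
Reagents that add atoms: N,N-dimethylformamide, CN(C)C=O
Why: In situ protection of the aldehyde as its α-amino alkoxide (Comins method), lithiation of the last arene position between two methoxy groups and a second formylation; both aldehydes are released on aqueous work-up.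

Step 17
Reactants: 29 tri-O-methyl dialdehyde
Product: 30 5-[(1R)-1-[(1R,4R,7R,10R)-11-hydroxyguai-5-en-4-yl]-3-methylbutyl]-2,4,6-trihydroxybenzene-1,3-dicarbaldehyde (target)
Conditions: NaSEt (10 equiv), DMF, 120 °C; 1 M HCl
Reagents that add atoms: none
Why: SN2 demethylation of the three aryl methyl ethers by thiolate, each ether being activated by an ortho or para formyl group, under basic conditions that the homoallylic tertiary alcohol and the alkene tolerate.

## Compound list

1 | 3-methylbutanal (isovaleraldehyde) | CC(C)CC=O | starting material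
2 | (E)-5-methylhex-2-enal | CC(C)C/C=C/C=O | intermediate
3 | 3,5-dimethoxyphenol | COc1cc(O)cc(OC)c1 | starting material
4 | (4R)-5,7-dimethoxy-4-(2-methylpropyl)chroman-2-ol, both anomers | CC(C)C[C@@H]1CC(O)Oc2cc(OC)cc(OC)c21 | intermediate
5 | (4R)-5,7-dimethoxy-4-(2-methylpropyl)-3,4-dihydro-2H-chromen-2-one | CC(C)C[C@@H]1CC(=O)Oc2cc(OC)cc(OC)c21 | intermediate
6 | lithium enolate of 5 | CC(C)C[C@@H]1C=C(O[Li])Oc2cc(OC)cc(OC)c21 | intermediate
7 | (3R,4R)-5,7-dimethoxy-3-methyl-4-(2-methylpropyl)-3,4-dihydro-2H-chromen-2-one (trans) | CC(C)C[C@@H]1[C@@H](C)C(=O)Oc2cc(OC)cc(OC)c21 | intermediate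
8 | lithium enolate of 7 | CC(C)C[C@@H]1C(C)=C(O[Li])Oc2cc(OC)cc(OC)c21 | intermediate
9 | (3R,4S)-3-(3-iodopropyl)-5,7-dimethoxy-3-methyl-4-(2-methylpropyl)-3,4-dihydro-2H-chromen-2-one (methyl cis to isobutyl) | CC(C)C[C@@H]1[C@@](C)(CCCI)C(=O)Oc2cc(OC)cc(OC)c21 | intermediate
10 | (2R)-2-[(1S)-1-(2-hydroxy-4,6-dimethoxyphenyl)-3-methylbutyl]-2-methylcyclopentan-1-one | CC(C)C[C@@H](c1c(O)cc(OC)cc1OC)[C@@]1(C)CCCC1=O | intermediate
11 | (2R)-2-methyl-2-[(1S)-3-methyl-1-(2,4,6-trimethoxyphenyl)butyl]cyclopentan-1-one | CC(C)C[C@@H](c1c(OC)cc(OC)cc1OC)[C@@]1(C)CCCC1=O | intermediate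
12 | potassium enolate of 11 | CC(C)C[C@@H](c1c(OC)cc(OC)cc1OC)[C@@]1(C)CCC=C1O[K] | intermediate
13 | (5R)-5-methyl-5-[(1R)-3-methyl-1-(2,4,6-trimethoxyphenyl)butyl]cyclopent-1-en-1-yl trifluoromethanesulfonate | CC(C)C[C@@H](c1c(OC)cc(OC)cc1OC)[C@@]1(C)CCC=C1OS(=O)(=O)C(F)(F)F | intermediate
14 | 3-methylbut-2-enal | CC(C)=CC=O | starting material
15 | 3-methylbut-2-enal p-toluenesulfonylhydrazone | CC(C)=C/C=N/NS(=O)(=O)c1ccc(C)cc1 | intermediate
16 | 3,3-dimethylcyclopropene | CC1(C)C=C1 | intermediate
17 | (4-bromobut-1-yn-1-yl)trimethylsilane | C[Si](C)(C)C#CCCBr | starting material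
18 | [4-(trimethylsilyl)but-3-yn-1-yl]magnesium bromide | C[Si](C)(C)C#CCC[Mg]Br | intermediate
19 | [(1S,3S)-2,2-dimethyl-3-(4-trimethylsilylbut-3-yn-1-yl)cyclopropyl]magnesium bromide (cis) | Br[Mg][C@H]1[C@H](C1(C)C)CCC#C[Si](C)(C)C | intermediate
20 | [(1S,3S)-2,2-dimethyl-3-(4-trimethylsilylbut-3-yn-1-yl)cyclopropyl]zinc bromide (cis) | Br[Zn][C@H]1[C@H](C1(C)C)CCC#C[Si](C)(C)C | intermediate
21 | 2-[(1R)-1-{(1R)-2-[(1S,3R)-2,2-dimethyl-3-(4-trimethylsilylbut-3-yn-1-yl)cyclopropyl]-1-methylcyclopent-2-en-1-yl}-3-methylbutyl]-1,3,5-trimethoxybenzene | CC(C)C[C@@H](c1c(OC)cc(OC)cc1OC)[C@@]1(C)CCC=C1[C@H]2[C@H](C2(C)C)CCC#C[Si](C)(C)C | intermediate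
22 | 2-[(1R)-1-{(1R)-2-[(1S,3R)-3-(but-3-yn-1-yl)-2,2-dimethylcyclopropyl]-1-methylcyclopent-2-en-1-yl}-3-methylbutyl]-1,3,5-trimethoxybenzene | CC(C)C[C@@H](c1c(OC)cc(OC)cc1OC)[C@@]1(C)CCC=C1[C@H]2[C@H](C2(C)C)CCC#C | intermediate
23 | (1R,4R,7R)-4-[(1R)-3-methyl-1-(2,4,6-trimethoxyphenyl)butyl]guaia-5,10(14)-dien-11-ol | CC(C)C[C@@H](c1c(OC)cc(OC)cc1OC)[C@@]1(C)CC[C@H]2C1=C[C@H](C(C)(C)O)CCC2=C | intermediate
24 | (1R,4R,7R,10R)-4-[(1R)-3-methyl-1-(2,4,6-trimethoxyphenyl)butyl]guai-5-en-11-ol | CC(C)C[C@@H](c1c(OC)cc(OC)cc1OC)[C@@]1(C)CC[C@H]2C1=C[C@H](C(C)(C)O)CC[C@H]2C | intermediate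
25 | lithium alkoxide of 24 lithiated at arene C3' | CC(C)C[C@@H](c1c(OC)c([Li])c(OC)cc1OC)[C@@]1(C)CC[C@H]2C1=C[C@H](C(C)(C)O[Li])CC[C@H]2C | intermediate
26 | (1R,4R,7R,10R)-4-[(1R)-1-(3-formyl-2,4,6-trimethoxyphenyl)-3-methylbutyl]guai-5-en-11-ol | CC(C)C[C@@H](c1c(OC)c(C=O)c(OC)cc1OC)[C@@]1(C)CC[C@H]2C1=C[C@H](C(C)(C)O)CC[C@H]2C | intermediate
27 | dilithium α-(dimethylamino) alkoxide of 26 (hemiaminal carbon unselective) | CC(C)C[C@@H](c1c(OC)c(C(O[Li])N(C)C)c(OC)cc1OC)[C@@]1(C)CC[C@H]2C1=C[C@H](C(C)(C)O[Li])CC[C@H]2C | intermediate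
28 | 27 lithiated at arene C5' | CC(C)C[C@@H](c1c(OC)c(C(O[Li])N(C)C)c(OC)c([Li])c1OC)[C@@]1(C)CC[C@H]2C1=C[C@H](C(C)(C)O[Li])CC[C@H]2C | intermediate
29 | (1R,4R,7R,10R)-4-[(1R)-1-(3,5-diformyl-2,4,6-trimethoxyphenyl)-3-methylbutyl]guai-5-en-11-ol | CC(C)C[C@@H](c1c(OC)c(C=O)c(OC)c(C=O)c1OC)[C@@]1(C)CC[C@H]2C1=C[C@H](C(C)(C)O)CC[C@H]2C | intermediate
30 | 5-[(1R)-1-[(1R,4R,7R,10R)-11-hydroxyguai-5-en-4-yl]-3-methylbutyl]-2,4,6-trihydroxybenzene-1,3-dicarbaldehyde | CC(C)C[C@@H](c1c(O)c(C=O)c(O)c(C=O)c1O)[C@@]1(C)CC[C@H]2C1=C[C@H](C(C)(C)O)CC[C@H]2C | target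

## Step count and risks

Total step count: 17. Longest linear sequence: 15 steps (steps 1–8, then 11–17).

**Step 13 (gold cascade).** The seven-membered closure may be slower than gold-catalysed hydration of the alkyne, the alkene may attack through C5 to close a six-membered ring, or the C11 cation may lose a proton before water arrives.

**Step 14 (directed hydrogenation).** The directing hydroxyl is remote from the C10 methylene, so hydrogen delivery may be poorly face-selective, and over-reduction of the homoallylic C5=C6 alkene may compete.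
Fallback, setting out from 23 and coming back at 24: hydroboration of the 1,1-disubstituted alkene with 9-BBN from its less hindered C1–H face, then NaBO3 oxidation, would give the C14 primary alcohol F1. Selective tosylation of the primary hydroxyl (TsCl, pyridine) would give the tosylate F2, and LiEt3BH would reduce it to the C10 methyl group of 24.

**Step 11 (carbomagnesiation and Negishi coupling).** Transmetalation and reductive elimination between two hindered partners may be slow, so that the cyclopropylzinc is lost by protonation; enantio-induction in the carbomagnesiation may also be incomplete.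
Fallback, setting out from ketone 11 and cyclopropylmagnesium bromide 19 and coming back at 21: 19, transmetalated with CeCl3, would add to the carbonyl of 11 to give the tertiary cyclopropylcarbinol F3. Dehydration with Martin sulfurane toward C1, the only ring carbon next to the carbinol that bears hydrogen, would give 21 under non-ionising conditions.

## Further compounds

F1 | step 14 | (1R,4R,7R,10R)-4-[(1R)-3-methyl-1-(2,4,6-trimethoxyphenyl)butyl]guai-5-ene-11,14-diol | CC(C)C[C@@H](c1c(OC)cc(OC)cc1OC)[C@@]1(C)CC[C@H]2C1=C[C@H](C(C)(C)O)CC[C@H]2CO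
F2 | step 14 | 14-O-(p-toluenesulfonyl) derivative of F1 | CC(C)C[C@@H](c1c(OC)cc(OC)cc1OC)[C@@]1(C)CC[C@H]2C1=C[C@H](C(C)(C)O)CC[C@H]2COS(=O)(=O)c3ccc(C)cc3
F3 | step 11 | tertiary cyclopropylcarbinol from 11 and 19 (carbinol carbon unselective) | CC(C)C[C@@H](c1c(OC)cc(OC)cc1OC)[C@@]1(C)CCCC1(O)[C@H]2[C@H](C2(C)C)CCC#C[Si](C)(C)C
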